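## Structural features

The target is a hydroazulene (bicyclo[5.3.0]decene) of the guaiane type, esterified at C8 with (E)-p-coumaric acid. The cyclopentane (C1–C5) and the cycloheptene (C1, C5–C10) share the C1–C5 bond, and C1 is sp2: the only ring alkene, C1=C10, is tetrasubstituted and carries the C14 methyl. Four stereocentres are present, all S: C4 (methyl) next to C5 (ring-fusion hydrogen), and C7 (2-hydroxypropan-2-yl) next to C8 (acyloxy), the two pairs being separated by C6. Relative to C5–H, C4–H and C7–H lie on the same face and C8–H on the opposite one, so the C7 and C8 substituents are trans and both pseudo-equatorial. Fragile groups are the coumarate (free phenol, Michael acceptor, E-alkene), the tertiary alcohol 1,3 to the ester, and the C1=C10 alkene, which acid can move to C1=C5 with loss of C5. The real difficulty is the seven-membered ring bearing a tetrasubstituted ring-fusion alkene, with stereocentres on both sides of it that cannot communicate through a rigid framework. The key step exploits the fact that C9–C10(=C1)–C5–C6 is, in retrosynthetic terms, an isopropenyl group on a cyclopropane (C1, C5, C6) fused to the cyclopentane. C7, C8 and the whole C11 carbinol are then one terminal alkyne.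

## Logic of the disconnections

17 ⇒ 15 + 16. The aryl–C(β) bond of the cinnamate is cut (Heck). The phenol then enters unprotected in the last step and the coumarate is absent from all earlier chemistry. The forward step must give the E-alkene only and leave the tertiary alcohol and the tetrasubstituted alkene alone.

15 ⇒ 13 + 14. The ester C–O bond at C8 is cut. This reduces the problem to a diol; the forward acylation must distinguish the secondary C8–OH from the tertiary C11–OH.

13 ⇒ 12. The C8–O and C7–H bonds are removed together as a syn hydration of C7=C8. Both remaining stereocentres then come from one alkene. The forward step must put boron on C8, attack the face of C5–H, and spare C1=C10.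

12 ⇒ 11. The C4–H bond and one C15–H bond are removed (H2 across an exocyclic alkene). C4 becomes trigonal, so its configuration is set late by face selection next to C5. The forward step must add anti to C6 without migrating or reducing the other alkenes.

11 ⇒ 10. C4=C15 is traced back to a C4 ketone. The ketone is what the ring synthesis delivers; the olefination must be non-basic because C5–H in 10 is both α to the carbonyl and allylic.

10 ⇒ 8 + 9. The C8–C9 and C6–C7 bonds are cut, and C1–C6 is reconnected as a cyclopropane bond (retro (5+2)). This removes the seven-membered ring and the tetrasubstituted alkene in one operation and leaves a nine-carbon bicycle plus a purchased alkyne. The forward step must open C1–C6 and not C1–C5, and must orient the alkyne with the carbinol carbon towards C6.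

8 ⇒ 7. Only the oxidation level at C4 changes. The carbinol is the direct product of the ring-forming step, and a neutral oxidation is required.

7 ⇒ 5 (through 6). The two cyclopropane bonds to C5 (C5–C1 and C5–C6) are cut, returning a carbenoid carbon and a tethered 1,1-disubstituted alkene. The C4 carbinol stereocentre relays its configuration to C5 and C1, so the absolute configuration comes from the chiral pool and no asymmetric catalyst or diazo compound is needed. The forward step must cyclopropanate the proximal alkene of a conjugated diene.

5 ⇒ 1 + 2. The C2–C3 bond is cut between an allyl nucleophile and the CH2 of a three-carbon epoxide. Both pieces are purchased; the allyl anion is symmetrical, so only one constitution can form. The forward step must open the epoxide without touching the C–Cl bond or the stereocentre.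

## Other disconnections considered

Alternative 1: The cut is across C1–C5 and C8–C9 of the seven-membered ring only. In the forward direction 1,1,3,3-tetrabromopropan-2-one A2 and zinc–copper couple would generate a zinc oxyallyl cation that adds across the 2,5-positions of furan A1, and reductive debromination in the same flask would give the meso oxabicycle A3.
- In favour: bulk reagents, one flask, and a reaction type established on exactly these partners. On precedent and scalability of the key step it is better than the chosen plan. It also places the C8 oxygen at the outset, and the rigid bicycle offers good facial control.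
- Against: A3 is meso, so the absolute configuration needs a separate desymmetrisation. A3 lacks C2, C3, C4, C15 and the C11 unit; the C5–O bridge must be broken and C5 rebuilt as the ring-fusion CH; the C10 ketone must become C10–CH3 with C1=C10.
- Comparison: structurally A3 holds the seven-membered ring and one heteroatom, whereas 10 holds fourteen of fifteen skeletal carbons with C5 set. Mechanistically a stepwise cationic (4+3) is better understood than the proposed rhodium step. In step economy the chosen nine-step plan should be clearly shorter.

Alternative 2: The cut is the C1–C5 bond, with C5 reconnected to C10, which turns the hydroazulene into a trans-fused decalin of the eudesmane type. In the forward direction buffered solvolysis of an equatorial C1 sulfonate would trigger an antiperiplanar 1,2-shift of C5 from C10 to C1 (Wagner–Meerwein), and loss of the C1 proton would give the acetonide A4.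
- In favour: the reaction type is known on this skeleton class, which is better than the chosen plan. All four stereocentres would be set beforehand on a chair-locked decalin, and A4 is one hydrolysis away from 13, so its key-step product is more advanced than 10.
- Against: the oxygenated decalin precursor needs a long linear sequence. Proton loss can also occur towards C9 or C14, and the acetonide and tertiary ether must survive ionising conditions.
- Comparison: structure and stereochemistry are more secure than in the chosen plan, and the mechanism is stereospecific. Step economy is poorer, because the complexity is moved into the precursor.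

Alternative 3: The cut is C7–C8. In the forward direction SmI2 would reduce an α-bromo ester to a samarium enolate that adds to a tethered C8 aldehyde (intramolecular Reformatsky), closing the seven-membered ring and giving the β-hydroxy ester A5.
- In favour: mild, chemoselective and known for medium rings, again better precedented than the chosen key step. A5 would reach 13 by double methyl addition to the ester, so the endgame is as short as the chosen one.
- Against: the open-chain precursor must already contain the cis C4/C5 cyclopentane and a geometrically defined tetrasubstituted exocyclic C1=C10 alkene carrying a β,γ-unsaturated aldehyde that is prone to conjugation. C7 and C8 would be set in a flexible seven-membered transition state.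
- Comparison: both plans rely on substrate control for C7/C8, so they are equal on that point. The chosen plan creates C1=C10 in the ring-forming event instead of requiring it in advance, and should be shorter.

Key step: step 4

Remark: atom labels C1–C15 are guaiane positions and are used for every intermediate. In 8, C1 is the isopropenyl-bearing cyclopropane carbon, C5 the CH next to the C4 carbonyl, C6 the cyclopropane CH2, and C9/C10/C14 the isopropenyl group. 17 is (4S,5S,7S,8S).

Remark: the carbenoid cyclopropanation of step 2 is taken to place the carbinol trans to the cyclopropane CH2, as for simple hex-5-enyl oxiranes; on that basis (R)-epichlorohydrin leads to the (1R,5R) ketone 8.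

Step 1
Reactants: 1 2,3-dimethylbuta-1,3-diene; 2 (R)-epichlorohydrin [(2R)-2-(chloromethyl)oxirane]
Product: 5 (2R)-1-chloro-6-methyl-5-methylidenehept-6-en-2-ol, via allylpotassium reagent 3 (not isolated), via allylmagnesium chloride 4 (not isolated)
Conditions: 1 (3 equiv), LiTMP (lithium 2,2,6,6-tetramethylpiperidide), KOt-Bu, THF, −78 °C; MgCl2, −78 → −30 °C; CuI (5 mol %), 2, −30 → 0 °C; H2O
Reagents that add atoms: none
Why: Allylic metalation with a Schlosser-type superbase gives a symmetrical 2-substituted allyl anion, so either terminus leads to the same product; after exchange to magnesium, copper-catalysed SN2 opening of the epoxide at its CH2 should leave the C–Cl bond and the stereocentre of 2 untouched.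

Step 2
Reactants: 5 (2R)-1-chloro-6-methyl-5-methylidenehept-6-en-2-ol
Product: 7 (1R,2R,5R)-5-(prop-1-en-2-yl)bicyclo[3.1.0]hexan-2-ol, via dienyl oxirane 6 (not isolated)
Conditions: LiTMP (3 equiv), t-BuOMe, 0 °C → rt; H2O
Reagents that add atoms: none
Why: The chlorohydrin closes to the epoxide (Williamson), LiTMP lithiates the epoxide CH2 trans to the chain, and the lithium carbenoid adds across the tethered 1,1-disubstituted alkene (intramolecular carbenoid cyclopropanation); C5 and C1 follow stereospecifically from the carbinol centre, with the OH trans to the cyclopropane CH2.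

Step 3
Reactants: 7 (1R,2R,5R)-5-(prop-1-en-2-yl)bicyclo[3.1.0]hexan-2-ol
Product: 8 (1R,5R)-5-(prop-1-en-2-yl)bicyclo[3.1.0]hexan-2-one
Conditions: nPr4N[RuO4] (5 mol %), NMO (1.5 equiv), 4 Å MS, CH2Cl2, rt
Reagents that add atoms: none
Why: Ley–Griffith oxidation is neutral and alkene-tolerant, so the vinylcyclopropane and both cyclopropane stereocentres should be untouched; the carbinol stereocentre is deleted on purpose.

Step 4
Reactants: 8 (1R,5R)-5-(prop-1-en-2-yl)bicyclo[3.1.0]hexan-2-one; 9 2-methylbut-3-yn-2-ol
Product: 10 (8aR)-7-(2-hydroxypropan-2-yl)-4-methyl-3,5,8,8a-tetrahydroazulen-1(2H)-one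
Conditions: 9 (2 equiv, slow addition), [Rh(CO)2Cl]2 (5 mol %), ClCH2CH2Cl, 80 °C
Reagents that add atoms: none
Why: Proposed new method: monovalent rhodium binds the isopropenyl group of 8 and inserts into the peripheral C1–C6 cyclopropane bond to give a σ-alkyl (C6)/π-allyl (C1–C10–C9) trivalent rhodium species, 9 inserts into the Rh–C9 bond through its hydrogen-bearing carbon (C8), and C(sp2)–C(sp3) reductive elimination joins C7 to C6; the closest known reaction type is the [Rh(CO)2Cl]2-catalysed intermolecular (5+2) cycloaddition of monocyclic 1-substituted vinylcyclopropanes with terminal alkynes, extended here to a cyclopropane fused to a cyclopentanone. The seven-membered ring is closed by a two-bond union of a five-carbon and a two-carbon unit through an eight-membered rhodacycle, not by an end-to-end cyclisation, and the allyl shift itself places the tetrasubstituted C1=C10 alkene. No stereocentre is created: C5 is a spectator and keeps the configuration of the cyclopropane, while C7 and C8 emerge sp2. Bond selectivity is required and should be secured by the bicycle, because insertion into the ring-fusion bond C1–C5 would lead to a bridged bicyclo[4.3.1] rhodacycle with C1=C10 at a bridgehead. C1–C6 is also the less substituted bond, and the C4 carbonyl π system overlaps with C5–C6 and not with C1–C5. Alkyne orientation is required and should follow sterics: the carbinol-bearing carbon stays on rhodium, away from the first-formed C8–C9 bond, and therefore ends on C6. Slow addition of 9 limits alkyne oligomerisation, and the neutral medium protects the acidic C5–H of the β,γ-unsaturated ketone.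

Step 5
Reactants: 10 (8aR)-7-(2-hydroxypropan-2-yl)-4-methyl-3,5,8,8a-tetrahydroazulen-1(2H)-one
Product: 11 2-[(3aS)-8-methyl-3-methylidene-1,2,3,3a,4,7-hexahydroazulen-5-yl]propan-2-ol
Conditions: Cp2TiMe2 (3 equiv), toluene/THF, 65 °C, dark
Reagents that add atoms: dimethyltitanocene, C[Ti](C)(C1C=CC=C1)C1C=CC=C1
Why: Petasis methylenation through Cp2Ti=CH2 and an oxatitanacyclobutane is non-basic, so the doubly activated C5–H should not be enolised; the excess reagent covers the tertiary OH, whose titanium alkoxide is cleaved on work-up (the C5 descriptor changes from R to S by priority only).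

Step 6
Reactants: 11 2-[(3aS)-8-methyl-3-methylidene-1,2,3,3a,4,7-hexahydroazulen-5-yl]propan-2-ol
Product: 12 2-[(3S,3aS)-3,8-dimethyl-1,2,3,3a,4,7-hexahydroazulen-5-yl]propan-2-ol
Conditions: H2 (1 atm), RhCl(PPh3)3 (5 mol %), toluene, rt
Reagents that add atoms: none
Why: Homogeneous hydrogenation with RhCl(PPh3)3 selects the 1,1-disubstituted exocyclic alkene over the tri- and tetrasubstituted ones; syn delivery from the face carrying C5–H, anti to C6, should place C15 cis to C6 (4S).

Step 7
Reactants: 12 2-[(3S,3aS)-3,8-dimethyl-1,2,3,3a,4,7-hexahydroazulen-5-yl]propan-2-ol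
Product: 13 (3S,3aS,5S,6S)-5-(2-hydroxypropan-2-yl)-3,8-dimethyl-1,2,3,3a,4,5,6,7-octahydroazulen-6-ol
Conditions: BH3·THF (2.5 equiv), THF, 0 °C; NaOH, H2O2, 0 °C → rt
Reagents that add atoms: hydrogen peroxide, OO
Why: Syn hydroboration puts boron on the less substituted C8 and hydrogen on C7, from the convex face of the folded cycloheptadiene (the face of C5–H, since C6 is held below the C1=C10 plane); oxidation with retention should give 7S,8S with both new substituents pseudo-equatorial and trans, while the first equivalent of borane is consumed by the C11–OH and the tetrasubstituted alkene reacts more slowly.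

Step 8
Reactants: 13 (3S,3aS,5S,6S)-5-(2-hydroxypropan-2-yl)-3,8-dimethyl-1,2,3,3a,4,5,6,7-octahydroazulen-6-ol; 14 prop-2-enoyl chloride
Product: 15 (3S,3aS,5S,6S)-5-(2-hydroxypropan-2-yl)-3,8-dimethyl-1,2,3,3a,4,5,6,7-octahydroazulen-6-yl prop-2-enoate
Conditions: 14 (1.3 equiv), Et3N, CH2Cl2, −20 → 0 °C
Reagents that add atoms: none
Why: Acylation with a small acid chloride should take the secondary C8–OH and leave the hindered tertiary C11–OH; no stereocentre is touched.

Step 9
Reactants: 15 (3S,3aS,5S,6S)-5-(2-hydroxypropan-2-yl)-3,8-dimethyl-1,2,3,3a,4,5,6,7-octahydroazulen-6-yl prop-2-enoate; 16 4-iodophenol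
Product: 17 (3S,3aS,5S,6S)-5-(2-hydroxypropan-2-yl)-3,8-dimethyl-1,2,3,3a,4,5,6,7-octahydroazulen-6-yl (2E)-3-(4-hydroxyphenyl)prop-2-enoate
Conditions: 16 (1.2 equiv), Pd(OAc)2 (5 mol %), P(o-tol)3 (10 mol %), Et3N, MeCN, 80 °C
Reagents that add atoms: none
Why: Heck–Mizoroki arylation: oxidative addition of zerovalent palladium to the aryl iodide, syn carbopalladation at the acrylate terminus and syn β-hydride elimination should give the E-cinnamate only; the free phenol and tertiary alcohol are tolerated and the tetrasubstituted alkene is too hindered to insert.

## Compound list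

1 | 2,3-dimethylbuta-1,3-diene | CC(=C)C(C)=C | starting material
2 | (R)-epichlorohydrin, (2R)-2-(chloromethyl)oxirane | ClC[C@H]1CO1 | starting material
3 | [2-(prop-1-en-2-yl)prop-2-en-1-yl]potassium | C=C(C)C(=C)C[K] | intermediate
4 | chloro[2-(prop-1-en-2-yl)prop-2-en-1-yl]magnesium | C=C(C)C(=C)C[Mg]Cl | intermediate
5 | (2R)-1-chloro-6-methyl-5-methylidenehept-6-en-2-ol | ClC[C@H](O)CCC(=C)C(C)=C | intermediate
6 | (2R)-2-(4-methyl-3-methylidenepent-4-en-1-yl)oxirane | C1O[C@@H]1CCC(=C)C(C)=C | intermediate
7 | (1R,2R,5R)-5-(prop-1-en-2-yl)bicyclo[3.1.0]hexan-2-ol | CC(=C)[C@@]12CC[C@@H](O)[C@@H]1C2 | intermediate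
8 | (1R,5R)-5-(prop-1-en-2-yl)bicyclo[3.1.0]hexan-2-one | CC(=C)[C@@]12CCC(=O)[C@@H]1C2 | intermediate
9 | 2-methylbut-3-yn-2-ol | CC(C)(O)C#C | starting material
10 | (8aR)-7-(2-hydroxypropan-2-yl)-4-methyl-3,5,8,8a-tetrahydroazulen-1(2H)-one (11-hydroxy-15-norguaia-1(10),7-dien-4-one) | CC1=C2CCC(=O)[C@@H]2CC(C(C)(C)O)=CC1 | intermediate
11 | 2-[(3aS)-8-methyl-3-methylidene-1,2,3,3a,4,7-hexahydroazulen-5-yl]propan-2-ol | CC1=C2CCC(=C)[C@@H]2CC(C(C)(C)O)=CC1 | intermediate
12 | 2-[(3S,3aS)-3,8-dimethyl-1,2,3,3a,4,7-hexahydroazulen-5-yl]propan-2-ol | CC1=C2CC[C@H](C)[C@@H]2CC(C(C)(C)O)=CC1 | intermediate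
13 | (3S,3aS,5S,6S)-5-(2-hydroxypropan-2-yl)-3,8-dimethyl-1,2,3,3a,4,5,6,7-octahydroazulen-6-ol | CC1=C2CC[C@H](C)[C@@H]2C[C@H](C(C)(C)O)[C@@H](O)C1 | intermediate
14 | prop-2-enoyl chloride | C=CC(=O)Cl | starting material
15 | (3S,3aS,5S,6S)-5-(2-hydroxypropan-2-yl)-3,8-dimethyl-1,2,3,3a,4,5,6,7-octahydroazulen-6-yl prop-2-enoate | CC1=C2CC[C@H](C)[C@@H]2C[C@H](C(C)(C)O)[C@@H](OC(=O)C=C)C1 | intermediate
16 | 4-iodophenol | Oc1ccc(I)cc1 | starting material
17 | (3S,3aS,5S,6S)-5-(2-hydroxypropan-2-yl)-3,8-dimethyl-1,2,3,3a,4,5,6,7-octahydroazulen-6-yl (2E)-3-(4-hydroxyphenyl)prop-2-enoate | CC1=C2CC[C@H](C)[C@@H]2C[C@H](C(C)(C)O)[C@@H](OC(=O)/C=C/c2ccc(O)cc2)C1 | target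

Total step count: 9. Longest linear sequence: 9 steps (1 to 17); 2, 9, 14 and 16 are purchased.

## Least certain steps and fallbacks

Step 4 (key step, proposed new method). What is most likely to go wrong:
- rhodium inserts into the ring-fusion bond, or ring opening is so slow that alkyne oligomerisation takes over;
- alkyne insertion occurs with the reverse orientation;
- the β,γ-alkene migrates into conjugation at 80 °C, with loss of C5.

Fallback from known chemistry: replace the metal-mediated union by a thermal divinylcyclopropane (Cope) rearrangement of a β-cyclopropyl cyclopentenone. It sets out from 9 and comes back at 10. Prop-2-yn-1-ol is converted by copper-catalysed methylmagnesiation and iodinolysis into (2Z)-3-iodo-2-methylprop-2-en-1-ol F1. 9 is hydrostannylated at its internal carbon (Bu3SnH, Mo(CO)3(CNt-Bu)3 cat.) to 2-methyl-3-(tributylstannyl)but-3-en-2-ol F2. Stille coupling of the two (Pd(PPh3)4, CuI, CsF) would give (2Z)-2,5-dimethyl-4-methylidenehex-2-ene-1,5-diol F3. Dioxaborolane-mediated asymmetric Simmons–Smith cyclopropanation of the primary allylic alcohol (Zn(CH2I)2, tartramide-derived butylboronate, antipode chosen for the 1R,2S product) would give [(1R,2S)-2-(3-hydroxy-3-methylbut-1-en-2-yl)-1-methylcyclopropyl]methanol F4, cis by stereospecific addition to the Z-alkene. Dess–Martin oxidation leads to (1R,2R)-2-(3-hydroxy-3-methylbut-1-en-2-yl)-1-methylcyclopropane-1-carbaldehyde F5, which is used at once. Stetter addition to but-3-en-2-one (thiazolium salt, Et3N) gives 1-[(1R,2R)-2-(3-hydroxy-3-methylbut-1-en-2-yl)-1-methylcyclopropyl]pentane-1,4-dione F6. Intramolecular aldol condensation (KOH, MeOH, rt) gives 3-[(1R,2S)-2-(3-hydroxy-3-methylbut-1-en-2-yl)-1-methylcyclopropyl]cyclopent-2-en-1-one F7. Warming F7 in toluene (80–110 °C) should break the C8–C10 cyclopropane bond and form C5–C6 through a boat transition state. C1=C10 and C7=C8 appear, and the cyclopropane configuration is transferred to C5 (8aR), which is 10.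

Step 2. What is most likely to go wrong: the lithium carbenoid is consumed by dimerisation or C–H insertion, or the conjugated diene is attacked by the amide base, before the cyclopropane closes.

Fallback: replace the chiral-pool carbenoid by a catalytic asymmetric diazoketone cyclopropanation. It sets out from 1 and comes back at 8. The potassium reagent 3 opens oxirane to 5-methyl-4-methylidenehex-5-en-1-ol F8. TEMPO/PhI(OAc)2 in MeCN–H2O gives 5-methyl-4-methylidenehex-5-enoic acid F9. The acid chloride ((COCl)2, cat. DMF) and Me3SiCHN2 give 1-diazo-6-methyl-5-methylidenehept-6-en-2-one F10. Cu(MeCN)4PF6 with a tert-butyl bis(oxazoline) ligand (antipode chosen for 1R,5R) in CH2Cl2 should close the cyclopropane on the proximal alkene with loss of dinitrogen to give 8.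

Step 5. What is most likely to go wrong: enolisation towards C5 at 65 °C (racemisation, or migration of C1=C10 into the cyclopentenone), or stalling after titanation of the tertiary alcohol.

Fallback: replace the carbene transfer by a Peterson olefination. It sets out from 10 and comes back at 11. Me3SiCH2Li/CeCl3 (THF, −78 °C) adds to the ketone without enolisation, from the face of C5–H, to give (3S,3aR)-5-(2-hydroxypropan-2-yl)-8-methyl-3-[(trimethylsilyl)methyl]-1,2,3,3a,4,7-hexahydroazulen-3-ol F11. KH (THF, 0 °C → rt) then effects syn elimination of the silanolate to give 11.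

Step 7. What is most likely to go wrong: poor facial selectivity at C7=C8, because the two faces differ only through the fold imposed by C5; competing hydroboration of C1=C10 is a secondary concern.

Fallback: change from substrate control to reagent control. It sets out from 12 and comes back at 13 and makes no new isolated compound. Monoisopinocampheylborane (2.2 equiv, THF, −25 °C; then NaOH, H2O2) is used in the antipode matched to attack on the C5–H face; by analogy with 1-substituted cycloalkenes this is expected to be the reagent from (+)-α-pinene. Its bulk should also keep it off the tetrasubstituted alkene.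

## Further compounds

F1 | step 4 | (2Z)-3-iodo-2-methylprop-2-en-1-ol | OC/C(C)=C\I
F2 | step 4 | 2-methyl-3-(tributylstannyl)but-3-en-2-ol | CCCC[Sn](CCCC)(CCCC)C(=C)C(C)(C)O
F3 | step 4 | (2Z)-2,5-dimethyl-4-methylidenehex-2-ene-1,5-diol | OC/C(C)=C\C(=C)C(C)(C)O
F4 | step 4 | [(1R,2S)-2-(3-hydroxy-3-methylbut-1-en-2-yl)-1-methylcyclopropyl]methanol | OC[C@]1(C)C[C@@H]1C(=C)C(C)(C)O
F5 | step 4 | (1R,2R)-2-(3-hydroxy-3-methylbut-1-en-2-yl)-1-methylcyclopropane-1-carbaldehyde | O=C[C@]1(C)C[C@@H]1C(=C)C(C)(C)O
F6 | step 4 | 1-[(1R,2R)-2-(3-hydroxy-3-methylbut-1-en-2-yl)-1-methylcyclopropyl]pentane-1,4-dione | CC(=O)CCC(=O)[C@]1(C)C[C@@H]1C(=C)C(C)(C)O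
F7 | step 4 | 3-[(1R,2S)-2-(3-hydroxy-3-methylbut-1-en-2-yl)-1-methylcyclopropyl]cyclopent-2-en-1-one | O=C1CCC(=C1)[C@]2(C)C[C@@H]2C(=C)C(C)(C)O
F8 | step 2 | 5-methyl-4-methylidenehex-5-en-1-ol | C=C(C)C(=C)CCCO
F9 | step 2 | 5-methyl-4-methylidenehex-5-enoic acid | C=C(C)C(=C)CCC(=O)O
F10 | step 2 | 1-diazo-6-methyl-5-methylidenehept-6-en-2-one | C=C(C)C(=C)CCC(=O)C=[N+]=[N-]
F11 | step 5 | (3S,3aR)-5-(2-hydroxypropan-2-yl)-8-methyl-3-[(trimethylsilyl)methyl]-1,2,3,3a,4,7-hexahydroazulen-3-ol | CC1=C2CC[C@@](O)(C[Si](C)(C)C)[C@@H]2CC(C(C)(C)O)=CC1
F0 | step 7 | none | none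
A1 | alternative 1 | furan | c1ccoc1
A2 | alternative 1 | 1,1,3,3-tetrabromopropan-2-one | O=C(C(Br)Br)C(Br)Br
A3 | alternative 1 | meso-(1R,5S)-8-oxabicyclo[3.2.1]oct-6-en-3-one | O=C1C[C@@H]2C=C[C@H](C1)O2
A4 | alternative 2 | 8,11-O-isopropylidene acetal of (4S,5S,7S,8S)-guai-1(10)-ene-8,11-diol | CC1=C2CC[C@H](C)[C@@H]2C[C@H]3[C@@H](OC(C)(C)OC3(C)C)C1
A5 | alternative 3 | methyl (3S,3aS,5S,6S)-6-hydroxy-3,8-dimethyl-1,2,3,3a,4,5,6,7-octahydroazulene-5-carboxylate | CC1=C2CC[C@H](C)[C@@H]2C[C@H](C(=O)OC)[C@@H](O)C1
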